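**Retrosynthetic overview**
1. The 2,5-dimethoxy-1,4-benzoquinone is unmasked late from a hexasubstituted 1,2,4,5-tetramethoxybenzene ring. Either para pair of methoxy groups gives the same quinone, and both indole nitrogens carry Boc during that oxidation.
2. Feature used: in indole B the prenyl group sits on C7 next to N1, and C3 is bonded to the crowded central ring. N1, C7a, C7, C3a and C3 with all their substituents therefore fit on a 2-amino-3-prenylbenzoyl unit, and only C2–C3 is missing. That bond is cut back to a diaryl ketone (C3) and an N-formyl group (C2), which low-valent titanium joins.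
3. The C3–central ring bond comes from an aryllithium and a Weinreb amide, the central ring–indole A bond from a Negishi coupling, and the C7–prenyl bond from an α-selective Suzuki–Miyaura coupling.
4. Ring order: the central ring, indole A and the benzo ring of indole B are bought. The pyrrole ring of indole B is the only ring built (step 6), and the quinone is revealed in step 9.

Key step: step 6

Remark: the target has no stereocentre and no stereogenic double bond. Stereocentres that arise in two unisolated intermediates are racemic and vanish within the same step.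

**Step 1**
Reactants: 1 1,2,4,5-tetramethoxybenzene; 2 3-bromo-1-(triisopropylsilyl)indole
Product: 5 3-(2,3,5,6-tetramethoxyphenyl)-1-(triisopropylsilyl)indole, via (2,3,5,6-tetramethoxyphenyl)lithium 3 (not isolated), via chloro(2,3,5,6-tetramethoxyphenyl)zinc 4 (not isolated)
Conditions: 1 (1.3 equiv), n-BuLi (1.25 equiv), THF, 0 °C, 1.5 h; ZnCl2 (1.3 equiv), 0 °C to rt; then 2, Pd2(dba)3 (1.5 mol %), RuPhos (2-dicyclohexylphosphino-2',6'-diisopropoxybiphenyl, 6 mol %), THF, 65 °C
Reagents that add atoms: none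
Why: Directed ortho-lithiation takes a C–H flanked by two methoxy groups, ZnCl2 turns the aryllithium into a milder arylzinc, and a Negishi coupling under zerovalent palladium with a bulky dialkylbiarylphosphine suited to di-ortho-substituted partners joins it to C3 of the bromoindole, whose Si(i-Pr)3 group removes the acidic N–H and shields C2.

**Step 2**
Reactants: 6 2-amino-3-bromobenzoic acid
Product: 7 2-amino-3-bromo-N-methoxy-N-methylbenzamide
Conditions: MeNH(OMe)·HCl, EDC·HCl, HOBt, i-Pr2NEt, CH2Cl2, 0 °C to rt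
Reagents that add atoms: N,O-dimethylhydroxylamine hydrochloride, CNOC.Cl
Why: Carbodiimide/HOBt amide coupling to the Weinreb amide, in which the free alkoxyamine outruns the aniline nitrogen, a poor nucleophile flanked by bromine and by the carboxyl group.

**Step 3**
Reactants: 7 2-amino-3-bromo-N-methoxy-N-methylbenzamide; 8 4,4,5,5-tetramethyl-2-(3-methylbut-2-enyl)-1,3,2-dioxaborolane
Product: 9 2-amino-N-methoxy-N-methyl-3-(3-methylbut-2-enyl)benzamide
Conditions: PdCl2(IPent)(3-chloropyridine) (2 mol %; IPent = 1,3-bis[2,6-di(pentan-3-yl)phenyl]imidazol-2-ylidene), 5 M aq KOH, THF, 70 °C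
Reagents that add atoms: none
Why: Suzuki–Miyaura coupling of an allylic boronate, in which the very bulky N-heterocyclic carbene on palladium steers reductive elimination to the unsubstituted α-carbon so that the linear prenyl arene and not the 1,1-dimethylallyl isomer should form, while the free NH2 and the tertiary Weinreb amide tolerate the two-phase hydroxide medium.

**Step 4**
Reactants: 5 3-(2,3,5,6-tetramethoxyphenyl)-1-(triisopropylsilyl)indole; 9 2-amino-N-methoxy-N-methyl-3-(3-methylbut-2-enyl)benzamide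
Product: 13 [2-amino-3-(3-methylbut-2-enyl)phenyl][2,3,5,6-tetramethoxy-4-(1-triisopropylsilylindol-3-yl)phenyl]methanone, via aryllithium 10 (not isolated), via lithium anilide 11 (not isolated), via tetrahedral adduct 12 (not isolated)
Conditions: 5 (1.15 equiv), n-BuLi (1.1 equiv), THF, 0 °C, 2 h, then −78 °C; separately 9, n-BuLi (1.0 equiv), THF, −78 °C, 10 min; cannulation into 10, −78 to 0 °C; aq NH4Cl
Reagents that add atoms: none
Why: Acylation of an aryllithium by a Weinreb amide, a known route from 2-amino-N-methoxy-N-methylbenzamides to 2-aminobenzophenones: the only C–H of 5 between two methoxy groups is lithiated while Si(i-Pr)3 blocks indole C2, a sacrificial equivalent of n-BuLi removes the acidic N–H of 9 beforehand so that 10 is not quenched, and the chelated adduct 12 persists until the quench so that no second addition takes place.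

**Step 5**
Reactants: 13 [2-amino-3-(3-methylbut-2-enyl)phenyl][2,3,5,6-tetramethoxy-4-(1-triisopropylsilylindol-3-yl)phenyl]methanone
Product: 14 N-{2-(3-methylbut-2-enyl)-6-[2,3,5,6-tetramethoxy-4-(1-triisopropylsilylindol-3-yl)benzoyl]phenyl}formamide
Conditions: HCO2H, Ac2O, 55 °C, 2 h (gives AcOCHO); then 13, THF, 0 °C to rt
Reagents that add atoms: acetic formic anhydride, CC(=O)OC=O (made beforehand from formic acid, O=CO, and acetic anhydride, CC(=O)OC(C)=O)
Why: N-Formylation with the mixed anhydride, whose small and more electrophilic formyl carbon is transferred selectively even to this hindered, hydrogen-bonded 2-aminobenzophenone nitrogen, under conditions too mild to touch the prenyl alkene or the N–Si bond.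

**Step 6**
Reactants: 14 N-{2-(3-methylbut-2-enyl)-6-[2,3,5,6-tetramethoxy-4-(1-triisopropylsilylindol-3-yl)benzoyl]phenyl}formamide
Product: 16 7-(3-methylbut-2-enyl)-3-[2,3,5,6-tetramethoxy-4-(1-triisopropylsilylindol-3-yl)phenyl]-1H-indole, via cyclic titanium diolate 15 (not isolated)
Conditions: TiCl3 (4 equiv), Zn dust (8 equiv), THF, reflux, Ar; 14 added over 2 h (final 0.02 M); filtration through silica
Reagents that add atoms: none
Why: Low-valent titanium made in the flask from TiCl3 and zinc binds both carbonyl oxygens and passes an electron to the diaryl ketone, the easier carbonyl to reduce; the titanium-bound ketyl carbon (future C3) attacks the formamide carbon (future C2) to give the cis-diolate 15, and further low-valent titanium removes both oxygens as titanium oxide species, which leaves the C2=C3 double bond of an aromatic pyrrole ring. The closest known reaction type is the Fürstner indole synthesis, the McMurry-type reductive coupling of 2-acylanilides (oxo-amides), which covers N-acylated 2-aminobenzophenones and tolerates a free amide N–H. The one ring closed, N1–C2–C3–C3a–C7a, forms by a 5-exo-trig attack on the formyl C=O, both reacting carbons being held ortho to each other on the same benzene ring. No stereocentre remains: C2 and C3 of 15 are set cis by the bridging titanium, are racemic, and are flattened in the deoxygenation. The step needs intramolecular ketone–amide coupling in preference to pinacol dimerisation or plain reduction of the ketone, and this is secured by the two methoxy groups and the formamido group ortho to the carbonyl, which keep a second ketone away, by the short tether, and by slow addition at high dilution. The prenyl alkene, the aryl methyl ethers and the N–Si bond are not reducible under these conditions, and the excess zinc consumes any HCl that could attack them.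

**Step 7**
Reactants: 16 7-(3-methylbut-2-enyl)-3-[2,3,5,6-tetramethoxy-4-(1-triisopropylsilylindol-3-yl)phenyl]-1H-indole
Product: 17 3-[4-(1H-indol-3-yl)-2,3,5,6-tetramethoxyphenyl]-7-(3-methylbut-2-enyl)-1H-indole
Conditions: Bu4NF (1.2 equiv), THF, 0 °C to rt
Reagents that add atoms: none
Why: Fluoride-induced cleavage of the N–Si bond, placed before the oxidation because basic fluoride would attack the vinylogous ester units of the quinone, with any material that lost silicon in step 6 converging here.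

**Step 8**
Reactants: 17 3-[4-(1H-indol-3-yl)-2,3,5,6-tetramethoxyphenyl]-7-(3-methylbut-2-enyl)-1H-indole
Product: 18 tert-butyl 3-{4-[1-(tert-butoxycarbonyl)indol-3-yl]-2,3,5,6-tetramethoxyphenyl}-7-(3-methylbut-2-enyl)indole-1-carboxylate
Conditions: Boc2O (3 equiv), DMAP (0.2 equiv), MeCN, rt
Reagents that add atoms: di-tert-butyl dicarbonate, CC(C)(C)OC(=O)OC(=O)OC(C)(C)C
Why: DMAP-catalysed N-tert-butoxycarbonylation of both indoles, which draws electron density out of both pyrrole rings so that the tetramethoxybenzene ring is left as the most easily oxidised π system for step 9.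

**Step 9**
Reactants: 18 tert-butyl 3-{4-[1-(tert-butoxycarbonyl)indol-3-yl]-2,3,5,6-tetramethoxyphenyl}-7-(3-methylbut-2-enyl)indole-1-carboxylate
Product: 19 2,5-dimethoxy-3-[1-(tert-butoxycarbonyl)indol-3-yl]-6-[1-(tert-butoxycarbonyl)-7-(3-methylbut-2-enyl)indol-3-yl]-1,4-benzoquinone
Conditions: (NH4)2Ce(NO3)6 (2.3 equiv), MeCN–CH2Cl2–H2O, 0 °C, 20 min
Reagents that add atoms: water, O
Why: Oxidative demethylation of a hydroquinone dimethyl ether by tetravalent cerium, in which two one-electron oxidations of the central ring, each followed by attack of water at a methoxy-bearing carbon of a para pair and loss of methanol, give the para-quinone, both para pairs lead to the same product, and N-Boc indoles and an isolated trisubstituted alkene are oxidised less readily than the tetraalkoxyarene.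

**Step 10**
Reactants: 19 2,5-dimethoxy-3-[1-(tert-butoxycarbonyl)indol-3-yl]-6-[1-(tert-butoxycarbonyl)-7-(3-methylbut-2-enyl)indol-3-yl]-1,4-benzoquinone
Product: 20 2,5-dimethoxy-3-(1H-indol-3-yl)-6-[7-(3-methylbut-2-enyl)-1H-indol-3-yl]-1,4-benzoquinone (target)
Conditions: NaOMe (0.3 equiv), dry MeOH–THF, 0 °C to rt; AcOH quench
Reagents that add atoms: none
Why: Methoxide-catalysed methanolysis of the two indole carbamates (the indolide is a good leaving group), chosen because attack of methoxide at the methoxy-bearing quinone carbons only exchanges OMe for OMe and because no acid is present that could cyclise the prenyl group onto N1.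

**Compound list**
1 | 1,2,4,5-tetramethoxybenzene | COc1cc(OC)c(OC)cc1OC | starting material
2 | 3-bromo-1-(triisopropylsilyl)indole | CC(C)[Si](C(C)C)(C(C)C)n1cc(Br)c2ccccc12 | starting material
3 | (2,3,5,6-tetramethoxyphenyl)lithium | [Li]c1c(OC)c(OC)cc(OC)c1OC | intermediate
4 | chloro(2,3,5,6-tetramethoxyphenyl)zinc | Cl[Zn]c1c(OC)c(OC)cc(OC)c1OC | intermediate
5 | 3-(2,3,5,6-tetramethoxyphenyl)-1-(triisopropylsilyl)indole | COc1cc(OC)c(OC)c(c2cn([Si](C(C)C)(C(C)C)C(C)C)c3ccccc23)c1OC | intermediate
6 | 2-amino-3-bromobenzoic acid | Nc1c(Br)cccc1C(=O)O | starting material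
7 | 2-amino-3-bromo-N-methoxy-N-methylbenzamide | CON(C)C(=O)c1cccc(Br)c1N | intermediate
8 | 4,4,5,5-tetramethyl-2-(3-methylbut-2-enyl)-1,3,2-dioxaborolane | CC(C)=CCB1OC(C)(C)C(C)(C)O1 | starting material
9 | 2-amino-N-methoxy-N-methyl-3-(3-methylbut-2-enyl)benzamide | CON(C)C(=O)c1cccc(CC=C(C)C)c1N | intermediate
10 | [2,3,5,6-tetramethoxy-4-(1-triisopropylsilylindol-3-yl)phenyl]lithium | [Li]c1c(OC)c(OC)c(c2cn([Si](C(C)C)(C(C)C)C(C)C)c3ccccc23)c(OC)c1OC | intermediate
11 | lithium anilide of 9 | CON(C)C(=O)c1cccc(CC=C(C)C)c1N[Li] | intermediate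
12 | dilithiated tetrahedral adduct of 10 and 11 (racemic) | CON(C)C(O[Li])(c1cccc(CC=C(C)C)c1N[Li])c1c(OC)c(OC)c(c2cn([Si](C(C)C)(C(C)C)C(C)C)c3ccccc23)c(OC)c1OC | intermediate
13 | [2-amino-3-(3-methylbut-2-enyl)phenyl][2,3,5,6-tetramethoxy-4-(1-triisopropylsilylindol-3-yl)phenyl]methanone | Nc1c(CC=C(C)C)cccc1C(=O)c1c(OC)c(OC)c(c2cn([Si](C(C)C)(C(C)C)C(C)C)c3ccccc23)c(OC)c1OC | intermediate
14 | N-{2-(3-methylbut-2-enyl)-6-[2,3,5,6-tetramethoxy-4-(1-triisopropylsilylindol-3-yl)benzoyl]phenyl}formamide | O=CNc1c(CC=C(C)C)cccc1C(=O)c1c(OC)c(OC)c(c2cn([Si](C(C)C)(C(C)C)C(C)C)c3ccccc23)c(OC)c1OC | intermediate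
15 | cyclic dichlorotitanium cis-2,3-diolate of the 3-aryl-7-prenylindoline (racemic, one enantiomer drawn) | Cl[Ti]1(Cl)O[C@H]2Nc3c(CC=C(C)C)cccc3[C@]2(O1)c1c(OC)c(OC)c(c2cn([Si](C(C)C)(C(C)C)C(C)C)c3ccccc23)c(OC)c1OC | intermediate
16 | 7-(3-methylbut-2-enyl)-3-[2,3,5,6-tetramethoxy-4-(1-triisopropylsilylindol-3-yl)phenyl]-1H-indole | COc1c(OC)c(c2c[nH]c3c(CC=C(C)C)cccc23)c(OC)c(OC)c1c1cn([Si](C(C)C)(C(C)C)C(C)C)c2ccccc12 | intermediate
17 | 3-[4-(1H-indol-3-yl)-2,3,5,6-tetramethoxyphenyl]-7-(3-methylbut-2-enyl)-1H-indole | COc1c(OC)c(c2c[nH]c3c(CC=C(C)C)cccc23)c(OC)c(OC)c1c1c[nH]c2ccccc12 | intermediate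
18 | tert-butyl 3-{4-[1-(tert-butoxycarbonyl)indol-3-yl]-2,3,5,6-tetramethoxyphenyl}-7-(3-methylbut-2-enyl)indole-1-carboxylate | COc1c(OC)c(c2cn(C(=O)OC(C)(C)C)c3c(CC=C(C)C)cccc23)c(OC)c(OC)c1c1cn(C(=O)OC(C)(C)C)c2ccccc12 | intermediate
19 | 2,5-dimethoxy-3-[1-(tert-butoxycarbonyl)indol-3-yl]-6-[1-(tert-butoxycarbonyl)-7-(3-methylbut-2-enyl)indol-3-yl]-1,4-benzoquinone | COC1=C(c2cn(C(=O)OC(C)(C)C)c3ccccc23)C(=O)C(OC)=C(c2cn(C(=O)OC(C)(C)C)c3c(CC=C(C)C)cccc23)C1=O | intermediate
20 | 2,5-dimethoxy-3-(1H-indol-3-yl)-6-[7-(3-methylbut-2-enyl)-1H-indol-3-yl]-1,4-benzoquinone | COC1=C(c2c[nH]c3ccccc23)C(=O)C(OC)=C(c2c[nH]c3c(CC=C(C)C)cccc23)C1=O | target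

**Total step count:** 10. **Longest linear sequence:** 9 steps (steps 2–10: 6 → 7 → 9 → 13 → 14 → 16 → 17 → 18 → 19 → 20).

**Steps most likely to fail**

Step 6. The carbonyl carbon is flanked by three ortho substituents. The ketone may therefore simply be reduced to the carbinol or the diarylmethane, or the coupling may stall before deoxygenation. The fallback makes the C3–aryl bond of indole B by cross-coupling onto a finished indole instead of closing the ring. It sets out from 5 and 8 and comes back at 18.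
- Commercial 7-bromoindole (Brc1cccc2cc[nH]c12) and 8 under the conditions of step 3 should give 7-(3-methylbut-2-enyl)-1H-indole F1.
- I2/KOH in DMF at 0 °C iodinates the far more nucleophilic C3 to give 3-iodo-7-(3-methylbut-2-enyl)-1H-indole F2. This is protected at once with Boc2O/DMAP as tert-butyl 3-iodo-7-(3-methylbut-2-enyl)indole-1-carboxylate F3.
- Compound 5 is lithiated to 10 as in step 4 and treated with ZnCl2 to give chloro[2,3,5,6-tetramethoxy-4-(1-triisopropylsilylindol-3-yl)phenyl]zinc F4.
- Negishi coupling of F4 with F3 (Pd2(dba)3, RuPhos, THF, 65 °C) gives tert-butyl 7-(3-methylbut-2-enyl)-3-[2,3,5,6-tetramethoxy-4-(1-triisopropylsilylindol-3-yl)phenyl]indole-1-carboxylate F5.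
- Bu4NF at 0 °C removes the silyl group to give tert-butyl 3-[4-(1H-indol-3-yl)-2,3,5,6-tetramethoxyphenyl]-7-(3-methylbut-2-enyl)indole-1-carboxylate F6, and Boc2O/DMAP leads to 18.

Step 9. Four methoxy groups twisted out of the ring plane raise the oxidation potential of the central ring. Electron transfer from the carbamate-bearing indole rings or from the alkene may then compete, and the acid formed may start to cleave the carbamates. The fallback moves the oxidation to the bare core and carries a masked hydroquinone through the same strategy, so that the end needs only dilute acid and air. It sets out from 1 (with 2 and 9 as partners) and comes back at 20.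
- (NH4)2Ce(NO3)6 in aqueous MeCN turns 1, which has no other oxidisable group, into 2,5-dimethoxy-1,4-benzoquinone F7.
- Na2S2O4 reduces F7 to 2,5-dimethoxybenzene-1,4-diol F8, and MeOCH2Cl/i-Pr2NEt gives 1,4-dimethoxy-2,5-bis(methoxymethoxy)benzene F9.
- F9 takes the place of 1. The operations of step 1 with 2 give 3-[2,5-dimethoxy-3,6-bis(methoxymethoxy)phenyl]-1-(triisopropylsilyl)indole F10.
- The operations of step 4 with 9 give [2-amino-3-(3-methylbut-2-enyl)phenyl][2,5-dimethoxy-3,6-bis(methoxymethoxy)-4-(1-triisopropylsilylindol-3-yl)phenyl]methanone F11.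
- Step 5 gives N-{2-[2,5-dimethoxy-3,6-bis(methoxymethoxy)-4-(1-triisopropylsilylindol-3-yl)benzoyl]-6-(3-methylbut-2-enyl)phenyl}formamide F12.
- Step 6 gives 3-[2,5-dimethoxy-3,6-bis(methoxymethoxy)-4-(1-triisopropylsilylindol-3-yl)phenyl]-7-(3-methylbut-2-enyl)-1H-indole F13.
- Step 7 gives 3-[4-(1H-indol-3-yl)-2,5-dimethoxy-3,6-bis(methoxymethoxy)phenyl]-7-(3-methylbut-2-enyl)-1H-indole F14.
- Dilute HCl in MeOH–THF at 40 °C cleaves both acetals to give 2-(1H-indol-3-yl)-3,6-dimethoxy-5-[7-(3-methylbut-2-enyl)-1H-indol-3-yl]benzene-1,4-diol F15, which air oxidises in the same flask to 20.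

Step 4. Three processes could erode the fragment union: proton transfer from the anilide to 10, addition of n-BuLi to the Weinreb amide during the pre-deprotonation, and sluggish attack on an amide deactivated by the neighbouring anionic nitrogen. The fallback masks the nitrogen in an aprotic form that is also the latent formyl group. It sets out from 9 and comes back at 14, so step 5 is not needed.
- Me2NCH(OMe)2 in toluene at 100 °C converts 9 into (E)-N'-{2-[methoxy(methyl)carbamoyl]-6-(3-methylbut-2-enyl)phenyl}-N,N-dimethylformamidine F16.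
- Aryllithium 10 adds to F16 at −78 to 0 °C. A water quench gives (E)-N,N-dimethyl-N'-{2-(3-methylbut-2-enyl)-6-[2,3,5,6-tetramethoxy-4-(1-triisopropylsilylindol-3-yl)benzoyl]phenyl}formamidine F17.
- AcOH–H2O–THF at 40 °C hydrolyses the amidine, expelling the more basic amine, to give formamide 14.
- Any material hydrolysed further to 13 is returned to 14 by step 5.

**Further compounds**
F1 | step 6 | 7-(3-methylbut-2-enyl)-1H-indole | CC(C)=CCc1cccc2cc[nH]c12
F2 | step 6 | 3-iodo-7-(3-methylbut-2-enyl)-1H-indole | CC(C)=CCc1cccc2c(I)c[nH]c12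
F3 | step 6 | tert-butyl 3-iodo-7-(3-methylbut-2-enyl)indole-1-carboxylate | CC(C)=CCc1cccc2c(I)cn(C(=O)OC(C)(C)C)c12
F4 | step 6 | chloro[2,3,5,6-tetramethoxy-4-(1-triisopropylsilylindol-3-yl)phenyl]zinc | Cl[Zn]c1c(OC)c(OC)c(c2cn([Si](C(C)C)(C(C)C)C(C)C)c3ccccc23)c(OC)c1OC
F5 | step 6 | tert-butyl 7-(3-methylbut-2-enyl)-3-[2,3,5,6-tetramethoxy-4-(1-triisopropylsilylindol-3-yl)phenyl]indole-1-carboxylate | COc1c(OC)c(c2cn(C(=O)OC(C)(C)C)c3c(CC=C(C)C)cccc23)c(OC)c(OC)c1c1cn([Si](C(C)C)(C(C)C)C(C)C)c2ccccc12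
F6 | step 6 | tert-butyl 3-[4-(1H-indol-3-yl)-2,3,5,6-tetramethoxyphenyl]-7-(3-methylbut-2-enyl)indole-1-carboxylate | COc1c(OC)c(c2cn(C(=O)OC(C)(C)C)c3c(CC=C(C)C)cccc23)c(OC)c(OC)c1c1c[nH]c2ccccc12
F7 | step 9 | 2,5-dimethoxy-1,4-benzoquinone | COC1=CC(=O)C(OC)=CC1=O
F8 | step 9 | 2,5-dimethoxybenzene-1,4-diol | COc1cc(O)c(OC)cc1O
F9 | step 9 | 1,4-dimethoxy-2,5-bis(methoxymethoxy)benzene | COCOc1cc(OC)c(OCOC)cc1OC
F10 | step 9 | 3-[2,5-dimethoxy-3,6-bis(methoxymethoxy)phenyl]-1-(triisopropylsilyl)indole | COCOc1cc(OC)c(OCOC)c(c2cn([Si](C(C)C)(C(C)C)C(C)C)c3ccccc23)c1OC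
F11 | step 9 | [2-amino-3-(3-methylbut-2-enyl)phenyl][2,5-dimethoxy-3,6-bis(methoxymethoxy)-4-(1-triisopropylsilylindol-3-yl)phenyl]methanone | Nc1c(CC=C(C)C)cccc1C(=O)c1c(OC)c(OCOC)c(c2cn([Si](C(C)C)(C(C)C)C(C)C)c3ccccc23)c(OC)c1OCOC
F12 | step 9 | N-{2-[2,5-dimethoxy-3,6-bis(methoxymethoxy)-4-(1-triisopropylsilylindol-3-yl)benzoyl]-6-(3-methylbut-2-enyl)phenyl}formamide | O=CNc1c(CC=C(C)C)cccc1C(=O)c1c(OC)c(OCOC)c(c2cn([Si](C(C)C)(C(C)C)C(C)C)c3ccccc23)c(OC)c1OCOC
F13 | step 9 | 3-[2,5-dimethoxy-3,6-bis(methoxymethoxy)-4-(1-triisopropylsilylindol-3-yl)phenyl]-7-(3-methylbut-2-enyl)-1H-indole | COCOc1c(OC)c(c2cn([Si](C(C)C)(C(C)C)C(C)C)c3ccccc23)c(OCOC)c(OC)c1c1c[nH]c2c(CC=C(C)C)cccc12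
F14 | step 9 | 3-[4-(1H-indol-3-yl)-2,5-dimethoxy-3,6-bis(methoxymethoxy)phenyl]-7-(3-methylbut-2-enyl)-1H-indole | COCOc1c(OC)c(c2c[nH]c3ccccc23)c(OCOC)c(OC)c1c1c[nH]c2c(CC=C(C)C)cccc12
F15 | step 9 | 2-(1H-indol-3-yl)-3,6-dimethoxy-5-[7-(3-methylbut-2-enyl)-1H-indol-3-yl]benzene-1,4-diol | COc1c(O)c(c2c[nH]c3c(CC=C(C)C)cccc23)c(OC)c(O)c1c1c[nH]c2ccccc12
F16 | step 4 | (E)-N'-{2-[methoxy(methyl)carbamoyl]-6-(3-methylbut-2-enyl)phenyl}-N,N-dimethylformamidine | CON(C)C(=O)c1cccc(CC=C(C)C)c1/N=C/N(C)C
F17 | step 4 | (E)-N,N-dimethyl-N'-{2-(3-methylbut-2-enyl)-6-[2,3,5,6-tetramethoxy-4-(1-triisopropylsilylindol-3-yl)benzoyl]phenyl}formamidine | CN(C)/C=N/c1c(CC=C(C)C)cccc1C(=O)c1c(OC)c(OC)c(c2cn([Si](C(C)C)(C(C)C)C(C)C)c3ccccc23)c(OC)c1OC
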